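## Analysis of the target

The target is a flavonol: ring A is fused to the 4-pyranone ring C, and ring B sits on C2. It has no stereocentre and no ring that is hard to close, so the whole problem is telling five oxygen atoms apart. O7 is a methyl ether, O5 and O4' are free phenols, and O3 (the enol oxygen of ring C) and O3' carry hydrogen sulfate groups. The sulfate half-esters are the sensitive groups: they are lost in protic or Lewis acid and make the molecule a polar salt, so they must go on late and be followed only by neutral chemistry. Ring A has the phloroglucinol pattern (O5, O7 and O1 on alternate carbons), so any route that acylates a symmetric ring A must later distinguish O5 from O7; ring B raises the same question between O3' and O4'. The strategy rests on one structural fact: C8a (bearing O1) and C4a (bearing the C4 carbonyl) are neighbours on ring A, and C4a has the C5 oxygen on its other side. An aryne spanning C4a and C8a with an alkoxy group on C5 is polarised so that an oxygen nucleophile enters at C8a and the carbon–carbon bond then forms at C4a. A single carboxylic acid that already holds C4, C3 with its oxygen, C2 and ring B can therefore deliver O1 and the aryl ketone in one operation.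

## Retrosynthetic reasoning

**25 to 24.** The last bonds cut are the two O–benzyl bonds at O5 and O4'. Hydrogenolysis is the only deprotection that is neutral enough to leave two sulfate half-esters intact, so the two oxygens that end as free phenols are the ones held as benzyl ethers throughout.

**24 to 23.** The two S–O bonds at O3 and O3' are cut next. The forward sulfation then has nothing to select, because diol 23 has exactly these two hydroxyls free.

**23 to 22.** O3 and O3' are the oxygens that must be unmasked in the presence of the benzyl ethers, so they are carried as methoxymethyl acetals. These survive base, fluoride and oxidants and fall to dilute acid before any sulfate is present.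

**22 to 21 to 20.** The C2=C3 double bond of flavone 22 is traced to flavanone 21 by dehydrogenation, and the O1–C2 bond of 21 to an oxa-Michael closure of the 2'-hydroxy chalcone 20. Cutting here leaves an open-chain ketone that already has O1 on C8a and the acyl carbon on C4a, which is what the key step produces.

**20 to 7 and 16.** Both bonds to ring A are cut at once: O1–C8a and C4–C4a. The aryne from silylaryl triflate 7 supplies the two adjacent ring carbons, and acid 16 supplies the carboxylate oxygen and the acyl group with the whole C4–C3–C2–ring B chain, the 3-oxygen included. The cut is made here because it is the only place where all five oxygens arrive already differentiated, on two fragments of similar size. The forward reaction must add the carboxylate at C8a, not C4a, and must transfer the acyl group to the aryl anion before that anion is protonated.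

**16 to 15 to 9 and 11.** The C2=C(aryl) double bond of the acid is cut by an aldol condensation between the enolate of ester 9 and aldehyde 11. Ester 9 comes from methyl glycolate 8 and aldehyde 11 from the mono-benzylated catechol aldehyde 10, in which the two ring B oxygens are already distinct.

**7 to 6 to 5 to 4 to 2 to 1.** The triflate is traced to phenol 6, and the benzyl ether of 6 to the symmetric silyl diol 5. The C–Si bond is deliberately made while ring A still has a mirror plane. The alternative would be to benzylate one hydroxyl of 1 first and make the other the directing carbamate. The metalation would then have to choose between two ortho positions that differ only in a benzyloxy versus a methoxy neighbour, and the benzylic CH2 would itself be exposed to the base. In bis-carbamate 2 the carbon between the two carbamates is the only one flanked by two strong directing groups, so lithiation and silylation go there (4). The symmetry of 4 and 5 lets the site of silylation be read directly, and the two oxygens are differentiated only afterwards by mono-benzylation and triflation.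

## Alternatives that were turned down

**Alternative 1:** The cut is at C4–C4a and O1–C2, between phloroglucinol A2 and the alpha-acyloxy beta-ketoester A3.
- **Forward step:** On strong heating without catalyst, A3 loses its ester alcohol to give an aroylketene. This C-acylates A2, and the neighbouring hydroxyl condenses onto the aryl ketone to close ring C, giving the 5,7-dihydroxyflavone A1.
- **For:** It is the shortest route. Ring A needs no protecting group, the symmetry of A2 removes any regiochemical question in the ring-forming step, and ring C is formed directly at the flavone oxidation level. On step economy it is stronger than the chosen route.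
- **Against:** Ketene formation needs far harsher heating than any step of the chosen route, in the presence of two pivalate esters and three free phenols, so acyl transfer between them is to be expected. Condensation through the ketone first would give the isomeric coumarin. The 7-O-methylation of A1 then relies on the chelation of O5–H, and the pivalates must be removed with base from an air-sensitive flavonol.
- **Comparison:** The chosen route is longer, but every oxygen is individually addressed from the start and no step depends on a reactivity difference between like hydroxyls.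

**Alternative 2:** The cut is at C3–C4 and O1–C2, between the benzodioxinone A5 and the alpha-alkoxy enamine A6.
- **Forward step:** Irradiation near 300 nm opens A5 to an ortho-quinoid ketene, which adds A6 across the C=C–N unit and then loses the secondary amine to give flavone A4.
- **For:** A4 is the same compound as flavone 22 of the chosen route, reached convergently in one ring-forming step and with no flavanone or dehydrogenation stage. After the key step this alternative is as strong as or stronger than the chosen one.
- **Against:** A5 needs a 2,6-dioxygenated benzoic acid whose two ortho oxygens must be told apart, so the ring A problem is not avoided and a carboxyl carbon is added to it. A6 is hydrolytically fragile. Each productive event releases one equivalent of a secondary amine, an excellent trap for the ketene. A4 absorbs strongly in the region used for the photolysis, so product screening and secondary photochemistry grow with conversion.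
- **Comparison:** The chosen route pays two extra steps after the key step but runs thermally, with no light-absorbing product in the way and no nucleophile released.

**Alternative 3:** The cut is at O1–C8a, in the 2,6-difluoroaryl 1,3-diketone A8.
- **Forward step:** With a mild carbonate base in a dipolar aprotic solvent, the enolate oxygen on the ring B side displaces one ortho fluoride and closes ring C, giving the 5-fluorochromone A7.
- **For:** The two fluorines of A8 are equivalent, so ring A regiochemistry is settled by symmetry. On this point the alternative is stronger than the chosen route, whose precursor needs a site-selective metalation and a mono-benzylation. The ring closure itself is very reliable.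
- **Against:** A7 still has fluorine where the target has O5. A second substitution by an oxygen nucleophile is needed on a chromone that also offers C2 to hard alkoxides (conjugate addition and opening of ring C) and carries a base-sensitive enol acetal on C3. Making A8 requires acylating an alpha-alkoxy ketone enolate with a hindered 2,6-disubstituted aroyl unit.
- **Comparison:** The chosen route has all ring A oxygens in place before the key step and never has to convert a carbon–fluorine bond into a carbon–oxygen bond on the finished heterocycle.

Key step: step 10

Assumption: the sulfate half-esters of 24 and 25 are written in the neutral hydrogen sulfate form of the target; in practice 24 would be handled as its bis(triethylammonium) salt and 25 liberated from the salt by cation exchange at the end.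

## Route

Step 1
Reactants: 1 5-methoxyresorcinol
Product: 2 5-methoxy-1,3-phenylene bis(N,N-diethylcarbamate)
Conditions: Et2NCOCl, K2CO3, MeCN, reflux
Reagents that add atoms: N,N-diethylcarbamoyl chloride, CCN(CC)C(=O)Cl
Why: O-acylation of both phenols with a carbamoyl chloride; the product keeps the mirror plane of 1 and carries two strong directing groups on either side of the carbon that must be silylated.

Step 2
Reactants: 2 5-methoxy-1,3-phenylene bis(N,N-diethylcarbamate)
Product: 4 5-methoxy-2-(trimethylsilyl)-1,3-phenylene bis(N,N-diethylcarbamate), via 2-lithio biscarbamate 3 (not isolated)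
Conditions: s-BuLi, TMEDA, THF, -78 °C; Me3SiCl, -78 °C to rt
Reagents that add atoms: chlorotrimethylsilane, C[Si](C)(C)Cl
Why: Directed ortho-metalation; the carbon between the two O-carbamates is bound and acidified by both, whereas the other two ring carbons have one carbamate and a weakly directing methoxy neighbour. The low temperature holds back the anionic Fries rearrangement, and the symmetric product shows the site of silylation directly.

Step 3
Reactants: 4 5-methoxy-2-(trimethylsilyl)-1,3-phenylene bis(N,N-diethylcarbamate)
Product: 5 5-methoxy-2-(trimethylsilyl)benzene-1,3-diol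
Conditions: LiAlH4, THF, 0 °C to reflux; aq. potassium sodium tartrate, pH near 7
Reagents that add atoms: none
Why: Hydride reduction of aryl carbamates expels the phenoxide and reduces the amide fragment to the amine. The medium is never acidic, which matters because the electron-rich aryl–silicon bond would be lost by ipso-protonation.

Step 4
Reactants: 5 5-methoxy-2-(trimethylsilyl)benzene-1,3-diol
Product: 6 3-(benzyloxy)-5-methoxy-2-(trimethylsilyl)phenol
Conditions: BnBr (1 equiv), K2CO3, acetone, rt
Reagents that add atoms: benzyl bromide, BrCc1ccccc1
Why: Williamson mono-etherification of a symmetric diol; the two hydroxyls are equivalent, so only one constitution of mono-ether can form. Unreacted 5 and the bis-ether are separated, and 5 is recycled.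

Step 5
Reactants: 6 3-(benzyloxy)-5-methoxy-2-(trimethylsilyl)phenol
Product: 7 3-(benzyloxy)-5-methoxy-2-(trimethylsilyl)phenyl trifluoromethanesulfonate
Conditions: PhNTf2, DBU, MeCN, 40 °C
Reagents that add atoms: N-phenylbis(trifluoromethanesulfonimide), O=S(=O)(N(c1ccccc1)S(=O)(=O)C(F)(F)F)C(F)(F)F
Why: Triflation of an ortho-silyl phenoxide with a mild triflyl donor under basic, acid-free conditions, the standard last step toward ortho-silylaryl triflates.

Step 6
Reactants: 8 methyl glycolate
Product: 9 methyl 2-(methoxymethoxy)acetate
Conditions: MOMCl, i-Pr2NEt, CH2Cl2, 0 °C to rt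
Reagents that add atoms: chloromethyl methyl ether, COCCl
Why: Acetal protection of the primary alcohol by alkylation with an alpha-chloro ether.

Step 7
Reactants: 10 4-(benzyloxy)-3-hydroxybenzaldehyde
Product: 11 4-(benzyloxy)-3-(methoxymethoxy)benzaldehyde
Conditions: MOMCl, i-Pr2NEt, CH2Cl2, 0 °C to rt
Reagents that add atoms: chloromethyl methyl ether, COCCl
Why: Same acetal protection on the phenol; the two catechol oxygens of ring B are now distinguished as benzyl (permanent) and methoxymethyl (temporary).

Step 8
Reactants: 9 methyl 2-(methoxymethoxy)acetate; 11 4-(benzyloxy)-3-(methoxymethoxy)benzaldehyde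
Product: 15 methyl (Z)-3-[4-(benzyloxy)-3-(methoxymethoxy)phenyl]-2-(methoxymethoxy)prop-2-enoate, via lithium enolate 12 (not isolated), via lithium aldolate 13 (not isolated), via beta-mesylate 14 (not isolated)
Conditions: LiN(i-Pr)2, THF, -78 °C; 11; MsCl, -78 to 0 °C; DBU, 0 °C to rt
Reagents that add atoms: none
Why: Aldol addition of the ester enolate to the aldehyde, then mesylation and E1cB elimination. The Z isomer (aryl trans to the ester) is the thermodynamically preferred alkene, and any E isomer can be carried on because the alkene geometry is erased in steps 11 and 12.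

Step 9
Reactants: 15 methyl (Z)-3-[4-(benzyloxy)-3-(methoxymethoxy)phenyl]-2-(methoxymethoxy)prop-2-enoate
Product: 16 (Z)-3-[4-(benzyloxy)-3-(methoxymethoxy)phenyl]-2-(methoxymethoxy)prop-2-enoic acid
Conditions: LiOH, THF/MeOH/H2O, rt; cold dilute HCl to pH 4
Reagents that add atoms: lithium hydroxide, [Li+].[OH-]
Why: Saponification of the methyl ester; the enol acetal and aryl acetal are stable to base and survive a brief cold acidification to pH 4.

Step 10
Reactants: 7 3-(benzyloxy)-5-methoxy-2-(trimethylsilyl)phenyl trifluoromethanesulfonate; 16 (Z)-3-[4-(benzyloxy)-3-(methoxymethoxy)phenyl]-2-(methoxymethoxy)prop-2-enoic acid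
Product: 20 (Z)-1-[2-(benzyloxy)-6-hydroxy-4-methoxyphenyl]-3-[4-(benzyloxy)-3-(methoxymethoxy)phenyl]-2-(methoxymethoxy)prop-2-en-1-one, via aryne 17 (not isolated), via aryl anion ester 18 (not isolated), via benzoxetene alkoxide 19 (not isolated)
Conditions: CsF (4 equiv), THF, 125 °C, sealed tube; aq. NH4Cl
Reagents that add atoms: none
Why: Fluoride attacks silicon and triflate leaves, giving aryne 17 across C4a and C8a, while CsF also turns 16 into its cesium carboxylate. The carboxylate oxygen adds to C8a to give aryl anion 18, which attacks its own ester carbonyl to form the four-membered alkoxide 19; this opens to the ortho-acyl phenoxide, protonated on work-up to 20, so that O1–C8a and C4–C4a are both formed. The closest known reaction type is the insertion of arynes into the C–O bond of carboxylic acids to give ortho-hydroxyaryl ketones, which is established for cinnamic acids; mechanistically the second stage is an anionic Fries-type acyl shift. No ring is closed and no stereocentre is formed, and the Z alkene is not touched. The step needs regioselective addition to the unsymmetrical aryne: the inductively withdrawing benzyloxy group on C5 distorts the aryne so that the nucleophile enters at the remote carbon C8a and the charge develops at C4a beside that oxygen, and the weaker, opposing bias of the C7 methoxy group should not overturn this. It also needs acyl transfer to outrun protonation of 18, which the aprotic medium, the excess of CsF and the intramolecularity secure. The chelated cesium phenoxide of 20 is a poor nucleophile toward further aryne, and partial oxa-Michael closure to 21 under these conditions would be harmless because step 11 leads to the same compound.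

Step 11
Reactants: 20 (Z)-1-[2-(benzyloxy)-6-hydroxy-4-methoxyphenyl]-3-[4-(benzyloxy)-3-(methoxymethoxy)phenyl]-2-(methoxymethoxy)prop-2-en-1-one
Product: 21 rel-(2R,3R)-5-(benzyloxy)-2-[4-(benzyloxy)-3-(methoxymethoxy)phenyl]-7-methoxy-3-(methoxymethoxy)chroman-4-one (racemic, trans)
Conditions: NaOAc, EtOH, reflux
Reagents that add atoms: none
Why: 6-endo-trig oxa-Michael addition of the phenoxide to the enone, favoured by the second ortho substituent, which twists the open chalcone out of conjugation. C2 and C3 are set under thermodynamic control through the reversible ring opening, so the trans diequatorial racemate should predominate; both centres are removed in step 12.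

Step 12
Reactants: 21 rel-(2R,3R)-5-(benzyloxy)-2-[4-(benzyloxy)-3-(methoxymethoxy)phenyl]-7-methoxy-3-(methoxymethoxy)chroman-4-one
Product: 22 5-(benzyloxy)-2-[4-(benzyloxy)-3-(methoxymethoxy)phenyl]-7-methoxy-3-(methoxymethoxy)-4H-chromen-4-one
Conditions: DDQ, 1,4-dioxane, reflux
Reagents that add atoms: none
Why: Quinone dehydrogenation of a flavanone to a flavone; hydride is taken from C2, where the cation is stabilised by O1 and the para-alkoxy group of ring B, and loss of the C3 proton gives the chromone.

Step 13
Reactants: 22 5-(benzyloxy)-2-[4-(benzyloxy)-3-(methoxymethoxy)phenyl]-7-methoxy-3-(methoxymethoxy)-4H-chromen-4-one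
Product: 23 5-(benzyloxy)-2-[4-(benzyloxy)-3-hydroxyphenyl]-3-hydroxy-7-methoxy-4H-chromen-4-one
Conditions: HCl, MeOH/THF, 40 °C
Reagents that add atoms: none
Why: Acid-catalysed acetal exchange removes both methoxymethyl groups and leaves the benzyl and methyl ethers, so exactly the two hydroxyls to be sulfated are set free.

Step 14
Reactants: 23 5-(benzyloxy)-2-[4-(benzyloxy)-3-hydroxyphenyl]-3-hydroxy-7-methoxy-4H-chromen-4-one
Product: 24 5-(benzyloxy)-2-[4-(benzyloxy)-3-(sulfooxy)phenyl]-7-methoxy-4-oxo-4H-chromen-3-yl hydrogen sulfate (isolated as the bis(triethylammonium) salt)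
Conditions: SO3·NMe3 (excess), Et3N, DMF, 60 °C
Reagents that add atoms: sulfur trioxide–trimethylamine complex, C[N+](C)(C)S(=O)(=O)[O-]
Why: O-sulfation of phenolic and enolic hydroxyls by transfer of SO3 from an amine complex; with O5 and O4' benzylated there is no other hydroxyl, so exhaustive sulfation gives the 3,3'-disulfate.

Step 15
Reactants: 24 5-(benzyloxy)-2-[4-(benzyloxy)-3-(sulfooxy)phenyl]-7-methoxy-4-oxo-4H-chromen-3-yl hydrogen sulfate
Product: 25 target
Conditions: H2 (1 atm), Pd/C, MeOH/THF, rt; then H+-form sulfonic acid resin, 0 °C
Reagents that add atoms: none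
Why: Catalytic hydrogenolysis of the two aryl benzyl ethers under neutral conditions; sulfate salts are inert to hydrogen over palladium, and the tetrasubstituted, conjugated C2=C3 bond should not be reduced at ambient pressure.

## Compound list

1 | 5-methoxyresorcinol (5-methoxybenzene-1,3-diol) | COc1cc(O)cc(O)c1 | starting material
2 | 5-methoxy-1,3-phenylene bis(N,N-diethylcarbamate) | CCN(CC)C(=O)Oc1cc(OC)cc(OC(=O)N(CC)CC)c1 | intermediate
3 | 2-lithio-5-methoxy-1,3-phenylene bis(N,N-diethylcarbamate) | CCN(CC)C(=O)Oc1cc(OC)cc(OC(=O)N(CC)CC)c1[Li] | intermediate (not isolated)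
4 | 5-methoxy-2-(trimethylsilyl)-1,3-phenylene bis(N,N-diethylcarbamate) | CCN(CC)C(=O)Oc1cc(OC)cc(OC(=O)N(CC)CC)c1[Si](C)(C)C | intermediate
5 | 5-methoxy-2-(trimethylsilyl)benzene-1,3-diol | COc1cc(O)c([Si](C)(C)C)c(O)c1 | intermediate
6 | 3-(benzyloxy)-5-methoxy-2-(trimethylsilyl)phenol | COc1cc(O)c([Si](C)(C)C)c(OCc2ccccc2)c1 | intermediate
7 | 3-(benzyloxy)-5-methoxy-2-(trimethylsilyl)phenyl trifluoromethanesulfonate | COc1cc(OCc2ccccc2)c([Si](C)(C)C)c(OS(=O)(=O)C(F)(F)F)c1 | intermediate
8 | methyl glycolate | COC(=O)CO | starting material
9 | methyl 2-(methoxymethoxy)acetate | COCOCC(=O)OC | intermediate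
10 | 4-(benzyloxy)-3-hydroxybenzaldehyde | O=Cc1ccc(OCc2ccccc2)c(O)c1 | starting material
11 | 4-(benzyloxy)-3-(methoxymethoxy)benzaldehyde | COCOc1cc(C=O)ccc1OCc1ccccc1 | intermediate
12 | lithium enolate of methyl 2-(methoxymethoxy)acetate | [Li+].[O-]C(OC)=COCOC | intermediate (not isolated)
13 | lithium 1-[4-(benzyloxy)-3-(methoxymethoxy)phenyl]-3-methoxy-2-(methoxymethoxy)-3-oxopropan-1-olate (diastereomer mixture) | [Li+].[O-]C(c1ccc(OCc2ccccc2)c(OCOC)c1)C(OCOC)C(=O)OC | intermediate (not isolated)
14 | methyl 3-[4-(benzyloxy)-3-(methoxymethoxy)phenyl]-2-(methoxymethoxy)-3-[(methylsulfonyl)oxy]propanoate (diastereomer mixture) | COCOC(C(=O)OC)C(OS(C)(=O)=O)c1ccc(OCc2ccccc2)c(OCOC)c1 | intermediate (not isolated)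
15 | methyl (Z)-3-[4-(benzyloxy)-3-(methoxymethoxy)phenyl]-2-(methoxymethoxy)prop-2-enoate | COCO/C(=C\c1ccc(OCc2ccccc2)c(OCOC)c1)C(=O)OC | intermediate
16 | (Z)-3-[4-(benzyloxy)-3-(methoxymethoxy)phenyl]-2-(methoxymethoxy)prop-2-enoic acid | COCO/C(=C\c1ccc(OCc2ccccc2)c(OCOC)c1)C(=O)O | intermediate
17 | 3-(benzyloxy)-5-methoxy-1,2-didehydrobenzene (aryne) | COC1=CC#CC(OCc2ccccc2)=C1 | intermediate (not isolated)
18 | cesium 2-(benzyloxy)-4-methoxy-6-{[(Z)-3-[4-(benzyloxy)-3-(methoxymethoxy)phenyl]-2-(methoxymethoxy)prop-2-enoyl]oxy}benzenide | [Cs+].COCO/C(=C\c1ccc(OCc2ccccc2)c(OCOC)c1)C(=O)Oc1cc(OC)cc(OCc2ccccc2)[c-]1 | intermediate (not isolated)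
19 | cesium benzoxetene alkoxide (four-membered adduct of the aryl anion with its own ester carbonyl) | [Cs+].COCO/C(=C\c1ccc(OCc2ccccc2)c(OCOC)c1)C1([O-])Oc2cc(OC)cc(OCc3ccccc3)c21 | intermediate (not isolated)
20 | (Z)-1-[2-(benzyloxy)-6-hydroxy-4-methoxyphenyl]-3-[4-(benzyloxy)-3-(methoxymethoxy)phenyl]-2-(methoxymethoxy)prop-2-en-1-one | COCO/C(=C\c1ccc(OCc2ccccc2)c(OCOC)c1)C(=O)c1c(O)cc(OC)cc1OCc1ccccc1 | intermediate
21 | rel-(2R,3R)-5-(benzyloxy)-2-[4-(benzyloxy)-3-(methoxymethoxy)phenyl]-7-methoxy-3-(methoxymethoxy)chroman-4-one (racemic, trans) | COCOc1cc(ccc1OCc1ccccc1)[C@@H]1[C@H](C(=O)c2c(OCc3ccccc3)cc(OC)cc2O1)OCOC | intermediate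
22 | 5-(benzyloxy)-2-[4-(benzyloxy)-3-(methoxymethoxy)phenyl]-7-methoxy-3-(methoxymethoxy)-4H-chromen-4-one | COc1cc(OCc2ccccc2)c2c(=O)c(OCOC)c(-c3ccc(OCc4ccccc4)c(OCOC)c3)oc2c1 | intermediate
23 | 5-(benzyloxy)-2-[4-(benzyloxy)-3-hydroxyphenyl]-3-hydroxy-7-methoxy-4H-chromen-4-one | COc1cc(OCc2ccccc2)c2c(=O)c(O)c(-c3ccc(OCc4ccccc4)c(O)c3)oc2c1 | intermediate
24 | 5-(benzyloxy)-2-[4-(benzyloxy)-3-(sulfooxy)phenyl]-7-methoxy-4-oxo-4H-chromen-3-yl hydrogen sulfate (handled as bis(triethylammonium) salt) | COc1cc(OCc2ccccc2)c2c(=O)c(OS(=O)(=O)O)c(-c3ccc(OCc4ccccc4)c(OS(=O)(=O)O)c3)oc2c1 | intermediate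
25 | target | COc1cc(O)c2c(=O)c(OS(=O)(=O)O)c(-c3ccc(O)c(OS(=O)(=O)O)c3)oc2c1 | target

## Step count and least certain steps

Total: 15 steps. Longest linear sequence: 11 steps (steps 1 to 5, then 10 to 15); the acid branch (steps 6 to 9) joins at step 10.

**Step 10 (key step).** The most likely failure is protonation of the aryl anion 18 before the acyl group has migrated, which ends in simple O-arylation of the acid. This is possible because hydrogen fluoride equivalents are present once the acid has been deprotonated, and because the anion is stabilised, and so made less nucleophilic, by its two flanking oxygens. Slow conversion of the electron-rich, alpha-oxygenated carboxylate and decay of the aryne by other pathways would act in the same direction. Pre-forming and drying the cesium salt of 16 should reduce the proton supply. The fallback abandons the aryne and forms the C4–C4a bond by acylating a metallated phenoxide: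
- It sets out from phenol 6 and acid 16 and returns at chalcone 20.
- Ipso-iododesilylation of 6 with ICl at low temperature should give 3-(benzyloxy)-2-iodo-5-methoxyphenol F1, the silicon marking the position regiospecifically.
- Acid 16 is converted through its acyl imidazolide into (Z)-3-[4-(benzyloxy)-3-(methoxymethoxy)phenyl]-N-methoxy-2-(methoxymethoxy)-N-methylprop-2-enamide F2.
- F1 is deprotonated with MeMgCl, subjected to iodine–magnesium exchange with i-PrMgCl·LiCl and added to F2; the chelated tetrahedral adduct collapses on work-up to 20.

**Step 2.** The aryllithium 3 sits between two carbamoyl groups and may undergo anionic Fries migration before it is silylated. Silylation in this crowded pocket may be slow, and some metalation at the carbons next to the methoxy group cannot be excluded. The fallback makes the C–Si bond intramolecularly, by a retro-Brook shift from a bromide, and has no migrating acyl group: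
- It sets out from 1 and returns at 7.
- Both hydroxyls of 1 are protected as 1-methoxy-3,5-bis(methoxymethoxy)benzene F3.
- Lithiation between the two acetal oxygens with n-BuLi and quenching with 1,2-dibromotetrafluoroethane gives 2-bromo-5-methoxy-1,3-bis(methoxymethoxy)benzene F4.
- Methanolic HCl (harmless to an aryl bromide) gives the symmetric 2-bromo-5-methoxybenzene-1,3-diol F5, whose symmetry confirms the site.
- Mono-benzylation gives 3-(benzyloxy)-2-bromo-5-methoxyphenol F6, and hexamethyldisilazane gives [3-(benzyloxy)-2-bromo-5-methoxyphenoxy]trimethylsilane F7.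
- n-BuLi at -78 °C effects bromine–lithium exchange, faster than any attack on the benzyl ether, followed by 1,3-migration of silicon from oxygen to carbon; the resulting phenoxide is trapped with Tf2O to give 7.
- The site question of the lithiation remains in this fallback, but it is settled on a stable, symmetric bromide.

**Step 12.** Hydride abstraction at C2 may be slow because of the electron-withdrawing acetal oxygen on C3, and on prolonged heating DDQ may begin to oxidise the benzylic ethers. Incomplete closure in step 11 would also leave chalcone that DDQ does not convert. The fallback changes the order of events so that the oxidation is done on a free alpha-hydroxy ketone: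
- It sets out from 21 and returns at 23.
- The acetals of 21 are removed with HCl in methanol to give rel-(2R,3R)-5-(benzyloxy)-2-[4-(benzyloxy)-3-hydroxyphenyl]-3-hydroxy-7-methoxychroman-4-one F8.
- This dihydroflavonol is oxidised to the flavonol 23 with I2 and KOAc in hot AcOH, the classical dehydrogenation of 3-hydroxyflavanones, which proceeds through the enediol.

**Step 14.** Sulfation of the C3 hydroxyl may stop short, since it is hydrogen-bonded to the C4 carbonyl and flanked by ring B, and the polar half-ester salts may lose a sulfate during isolation. The fallback installs the sulfates as neutral diesters that can be chromatographed: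
- It sets out from 23 and returns at 24.
- 23 is treated with 2,2,2-trichloroethyl chlorosulfate, Et3N and DMAP to give 5-(benzyloxy)-2-{4-(benzyloxy)-3-[(2,2,2-trichloroethoxy)sulfonyloxy]phenyl}-7-methoxy-4-oxo-4H-chromen-3-yl 2,2,2-trichloroethyl sulfate F9.
- Reductive removal of the trichloroethyl groups with zinc and HCO2NH4 in methanol gives 24 as its ammonium salt, which enters step 15 unchanged.

## Further compounds

F1 | step 10 | 3-(benzyloxy)-2-iodo-5-methoxyphenol | COc1cc(O)c(I)c(OCc2ccccc2)c1
F2 | step 10 | (Z)-3-[4-(benzyloxy)-3-(methoxymethoxy)phenyl]-N-methoxy-2-(methoxymethoxy)-N-methylprop-2-enamide | COCO/C(=C\c1ccc(OCc2ccccc2)c(OCOC)c1)C(=O)N(C)OC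
F3 | step 2 | 1-methoxy-3,5-bis(methoxymethoxy)benzene | COCOc1cc(OC)cc(OCOC)c1
F4 | step 2 | 2-bromo-5-methoxy-1,3-bis(methoxymethoxy)benzene | COCOc1cc(OC)cc(OCOC)c1Br
F5 | step 2 | 2-bromo-5-methoxybenzene-1,3-diol | COc1cc(O)c(Br)c(O)c1
F6 | step 2 | 3-(benzyloxy)-2-bromo-5-methoxyphenol | COc1cc(O)c(Br)c(OCc2ccccc2)c1
F7 | step 2 | [3-(benzyloxy)-2-bromo-5-methoxyphenoxy]trimethylsilane | COc1cc(O[Si](C)(C)C)c(Br)c(OCc2ccccc2)c1
F8 | step 12 | rel-(2R,3R)-5-(benzyloxy)-2-[4-(benzyloxy)-3-hydroxyphenyl]-3-hydroxy-7-methoxychroman-4-one | Oc1cc(ccc1OCc1ccccc1)[C@@H]1[C@H](C(=O)c2c(OCc3ccccc3)cc(OC)cc2O1)O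
F9 | step 14 | 5-(benzyloxy)-2-{4-(benzyloxy)-3-[(2,2,2-trichloroethoxy)sulfonyloxy]phenyl}-7-methoxy-4-oxo-4H-chromen-3-yl 2,2,2-trichloroethyl sulfate | COc1cc(OCc2ccccc2)c2c(=O)c(OS(=O)(=O)OCC(Cl)(Cl)Cl)c(-c3ccc(OCc4ccccc4)c(OS(=O)(=O)OCC(Cl)(Cl)Cl)c3)oc2c1
A1 | alternative 1 | 2-[4-(benzyloxy)-3-(pivaloyloxy)phenyl]-5,7-dihydroxy-3-(pivaloyloxy)-4H-chromen-4-one | CC(C)(C)C(=O)Oc1c(-c2ccc(OCc3ccccc3)c(OC(=O)C(C)(C)C)c2)oc2cc(O)cc(O)c2c1=O
A2 | alternative 1 | phloroglucinol (benzene-1,3,5-triol) | Oc1cc(O)cc(O)c1
A3 | alternative 1 | ethyl 3-[4-(benzyloxy)-3-(pivaloyloxy)phenyl]-3-oxo-2-(pivaloyloxy)propanoate | CCOC(=O)C(OC(=O)C(C)(C)C)C(=O)c1ccc(OCc2ccccc2)c(OC(=O)C(C)(C)C)c1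
A4 | alternative 2 | 5-(benzyloxy)-2-[4-(benzyloxy)-3-(methoxymethoxy)phenyl]-7-methoxy-3-(methoxymethoxy)-4H-chromen-4-one | COc1cc(OCc2ccccc2)c2c(=O)c(OCOC)c(-c3ccc(OCc4ccccc4)c(OCOC)c3)oc2c1
A5 | alternative 2 | 5-(benzyloxy)-7-methoxy-2,2-dimethyl-4H-1,3-benzodioxin-4-one | COc1cc(OCc2ccccc2)c2c(c1)OC(C)(C)OC2=O
A6 | alternative 2 | 4-{1-[4-(benzyloxy)-3-(methoxymethoxy)phenyl]-2-(methoxymethoxy)ethenyl}morpholine | COCOC=C(N1CCOCC1)c1ccc(OCc2ccccc2)c(OCOC)c1
A7 | alternative 3 | 2-[4-(benzyloxy)-3-(methoxymethoxy)phenyl]-5-fluoro-7-methoxy-3-(methoxymethoxy)-4H-chromen-4-one | COCOc1c(-c2ccc(OCc3ccccc3)c(OCOC)c2)oc2cc(OC)cc(F)c2c1=O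
A8 | alternative 3 | 1-[4-(benzyloxy)-3-(methoxymethoxy)phenyl]-3-(2,6-difluoro-4-methoxyphenyl)-2-(methoxymethoxy)propane-1,3-dione | COCOC(C(=O)c1ccc(OCc2ccccc2)c(OCOC)c1)C(=O)c1c(F)cc(OC)cc1F
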